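**Plan**

- Locants: ring C1–C6, with C1 the C–OH carbon between side chain and methyl; chain C1′–C16′ counted from the benzylic carbon.
- Cuts: ring bonds C3–C4, C1–C2 and C1–C6 (benzannulation of a terminal enyne, a propenyl carbene complex and CO), then chain bonds C1′–C(sp) and C8′–C9′ (two copper-mediated allyl–alkynyl couplings).
- Feature used: ring C1(OH) lies between C2 (side chain) and C6 (CH3), and C4(OH) lies between the two ring CH groups C3 and C5. A propenyl(methoxy)carbene, one CO and a terminal alkyne assemble exactly this pattern as a 4-methoxyphenol.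
- Forward: geraniol gives (S)-dehydrolinalool 4; 4 and 8-bromogeranyl acetate 7 give the C16 chain; the alkyne becomes the 9′E alkene; the C1′ end becomes a propargyl terminus; the single ring is built last; O-demethylation runs through the quinone.
- Stereochemistry: C11′ (S) comes from Sharpless epoxidation of geraniol with L-(+)-diethyl tartrate, and its C–O bond is never broken afterwards. 2′E and 6′E come with 8-bromogeranyl acetate 7; 9′E comes from hydroxyl-directed trans-hydroalumination.

Key step: step 12

Remark: geranyl acetate is taken as purchased, and the optical purity of 23 is that set by the epoxidation in step 1, since no later step touches the C11′–O bond.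

**Route**

Step 1
Reactants: 1 geraniol
Product: 2 (2S,3S)-2,3-epoxygeraniol
Conditions: Ti(OiPr)4 (5 mol%), L-(+)-diethyl tartrate (7 mol%), t-BuOOH, 4 Å MS, CH2Cl2, −20 °C
Reagents that add atoms: tert-butyl hydroperoxide, CC(C)(C)OO
Why: Katsuki–Sharpless asymmetric epoxidation: the titanium tartrate catalyst binds the allylic hydroxyl and epoxidises only the C2=C3 bond, the L-(+)-tartrate ligand giving the (2S,3S)-epoxide whose C3 becomes C11′ of the target, while the isolated C6=C7 alkene is untouched.

Step 2
Reactants: 2 (2S,3S)-2,3-epoxygeraniol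
Product: 3 (2R,3S)-1-chloro-2,3-epoxy-3,7-dimethyloct-6-ene
Conditions: PPh3, CCl4, NaHCO3, reflux
Reagents that add atoms: carbon tetrachloride, ClC(Cl)(Cl)Cl
Why: Appel chlorination of the primary alcohol under buffered neutral conditions leaves the 2,3-epoxide closed and makes or breaks no bond at C2 or C3 (the C2 descriptor becomes R only because chlorine raises the priority of C1).

Step 3
Reactants: 3 (2R,3S)-1-chloro-2,3-epoxy-3,7-dimethyloct-6-ene
Product: 4 (S)-dehydrolinalool [(3S)-3,7-dimethyloct-6-en-1-yn-3-ol]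
Conditions: n-BuLi (3.2 equiv), THF, −40 → −20 °C; then aq. NH4Cl
Reagents that add atoms: none
Why: Base-induced double elimination of a 2,3-epoxy chloride to a terminal propargylic alcohol: lithiation at C1 opens the epoxide at the C2–O bond and a second elimination removes HCl, so the C3–O bond is never broken and the tertiary carbinol is obtained with (S) configuration.

Step 4
Reactants: 5 geranyl acetate
Product: 6 (2E,6E)-8-hydroxy-3,7-dimethylocta-2,6-dien-1-yl acetate
Conditions: SeO2 (cat.), t-BuOOH, salicylic acid (cat.), CH2Cl2, rt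
Reagents that add atoms: tert-butyl hydroperoxide, CC(C)(C)OO
Why: SeO2-catalysed allylic hydroxylation (Riley oxidation, ene reaction then [2,3]-sigmatropic shift) attacks the electron-rich C6=C7 alkene at its (E)-methyl group, while the acetoxy-deactivated C2=C3 alkene is left alone.

Step 5
Reactants: 6 (2E,6E)-8-hydroxy-3,7-dimethylocta-2,6-dien-1-yl acetate
Product: 7 (2E,6E)-8-bromo-3,7-dimethylocta-2,6-dien-1-yl acetate
Conditions: CBr4, PPh3, CH2Cl2, 0 °C
Reagents that add atoms: carbon tetrabromide, BrC(Br)(Br)Br
Why: Appel bromination of a primary allylic alcohol proceeds by SN2 displacement of the oxyphosphonium group, without allylic transposition and without touching the acetate.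

Step 6
Reactants: 4 (S)-dehydrolinalool; 7 (2E,6E)-8-bromo-3,7-dimethylocta-2,6-dien-1-yl acetate
Product: 8 (2E,6E,11S)-11-hydroxy-3,7,11,15-tetramethylhexadeca-2,6,14-trien-9-yn-1-yl acetate
Conditions: CuI (cat.), NaI, K2CO3, DMF, rt
Reagents that add atoms: none
Why: Copper-acetylide alkylation of a terminal alkyne with a primary allylic halide (iodide formed in situ by Finkelstein exchange) forms the C8′–C9′ bond at the unhindered CH2 terminus with retention of the 6E geometry, and the tertiary hydroxyl and the acetate are inert to K2CO3 in DMF.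

Step 7
Reactants: 8 (2E,6E,11S)-11-hydroxy-3,7,11,15-tetramethylhexadeca-2,6,14-trien-9-yn-1-yl acetate
Product: 9 (2E,6E,9E,11S)-3,7,11,15-tetramethylhexadeca-2,6,9,14-tetraene-1,11-diol
Conditions: NaAlH2(OCH2CH2OMe)2 (Red-Al, 3 equiv), THF, 0 °C → rt; aq. KNaC4H4O6
Reagents that add atoms: none
Why: Hydroxyl-directed trans-hydroalumination of a propargylic alcohol: the alkoxyaluminate adds H–Al anti across the alkyne and protonolysis gives only the 9′E alkene, while the same hydride cleaves the acetate reductively to the primary alcohol and leaves C11′ untouched.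

Step 8
Reactants: 9 (2E,6E,9E,11S)-3,7,11,15-tetramethylhexadeca-2,6,9,14-tetraene-1,11-diol
Product: 11 (6S,7E,10E,14E)-16-bromo-2,6,10,14-tetramethylhexadeca-2,7,10,14-tetraen-6-ol, via primary allylic mesylate 10 (not isolated)
Conditions: MsCl, Et3N, THF, −40 °C; then LiBr, THF, −40 → 0 °C
Reagents that add atoms: lithium bromide, [Li+].[Br-]; methanesulfonyl chloride, CS(=O)(=O)Cl (mesyl group of 10 only)
Why: Sulfonylation of the unhindered primary allylic hydroxyl is far faster than that of the tertiary one at −40 °C, and SN2 mesylate–bromide exchange gives the primary allylic bromide without ionising conditions, so the tertiary allylic alcohol and the alkene geometries are preserved.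

Step 9
Reactants: 11 (6S,7E,10E,14E)-16-bromo-2,6,10,14-tetramethylhexadeca-2,7,10,14-tetraen-6-ol; 12 trimethylsilylacetylene
Product: 13 (6S,7E,10E,14E)-2,6,10,14-tetramethyl-18-(trimethylsilyl)octadeca-2,7,10,14-tetraen-17-yn-6-ol
Conditions: CuI (cat.), NaI, K2CO3, DMF, rt
Reagents that add atoms: none
Why: The same copper-acetylide allylation as in step 6 joins C1′ to the alkyne by SN2 at the primary carbon, the silyl cap prevents a second allylation, and the base is too weak to touch the tertiary hydroxyl.

Step 10
Reactants: 13 (6S,7E,10E,14E)-2,6,10,14-tetramethyl-18-(trimethylsilyl)octadeca-2,7,10,14-tetraen-17-yn-6-ol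
Product: 14 (6S,7E,10E,14E)-2,6,10,14-tetramethyloctadeca-2,7,10,14-tetraen-17-yn-6-ol
Conditions: K2CO3, MeOH, 0 °C → rt
Reagents that add atoms: none
Why: Base-catalysed methanolysis of the C(sp)–Si bond (protodesilylation) is fast at or below room temperature, and K2CO3 in MeOH is too weak a base to isomerise the skipped enyne to an allene during the short reaction.

Step 11
Reactants: 15 (E)-1-bromoprop-1-ene; 16 chromium hexacarbonyl
Product: 19 pentacarbonyl[(2E)-1-methoxybut-2-en-1-ylidene]chromium, via (E)-prop-1-enyllithium 17 (not isolated), via lithium acylpentacarbonylchromate 18 (not isolated)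
Conditions: t-BuLi (2 equiv), Et2O, −78 °C; Cr(CO)6, Et2O, −78 °C → rt; Me3OBF4, CH2Cl2, 0 °C
Reagents that add atoms: trimethyloxonium tetrafluoroborate, C[O+](C)C.F[B-](F)(F)F; tert-butyllithium, [Li]C(C)(C)C (lithium of 17 and 18 only)
Why: Fischer carbene synthesis: bromine–lithium exchange with retention of alkene geometry gives the vinyllithium, which adds to a CO ligand of Cr(CO)6, and O-methylation of the acylchromate with the Meerwein salt gives the alkenyl(methoxy)carbene complex of zerovalent chromium.

Step 12
Reactants: 14 (6S,7E,10E,14E)-2,6,10,14-tetramethyloctadeca-2,7,10,14-tetraen-17-yn-6-ol; 19 pentacarbonyl[(2E)-1-methoxybut-2-en-1-ylidene]chromium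
Product: 21 2-[(2E,6E,9E,11S)-11-hydroxy-3,7,11,15-tetramethylhexadeca-2,6,9,14-tetraen-1-yl]-4-methoxy-6-methylphenol, via tricarbonylchromium arene complex 20 (not isolated)
Conditions: 19 (1.5 equiv), THF, 50 °C, Ar; then air, Et2O, rt
Reagents that add atoms: none
Why: Thermal loss of one CO from 19 opens a site on zerovalent chromium, the terminal alkyne of 14 inserts into the Cr=C bond with its CH end bonded to the methoxy-bearing carbene carbon (bond C3–C4), and CO insertion at the chain-bearing carbon (bond C1–C2) gives a chromium-bound dienylketene. The ring is closed by 6π-electrocyclisation of that dienylketene, which joins the ketene carbon C1 to the propenyl β-carbon C6; tautomerisation of the cyclohexadienone gives the phenol, held as the Cr(CO)3 complex 20 until air oxidation releases 21. This is the Dötz benzannulation of an alkenyl(alkoxy)carbene chromium complex with a terminal alkyne, a reaction type established for allyl-substituted alkynes (1,4-enynes) in isoprenoid quinone synthesis. No stereocentre is created, and C11′, the three E-alkenes and the tertiary hydroxyl are spectators under the neutral conditions at 50 °C. The selectivity needed is the regiochemistry of alkyne insertion, and the terminal alkyne secures it: the steric difference between H and the C1′ methylene places the chain next to the CO-derived carbon, ortho to the new hydroxyl. An alkenyl carbene in THF also favours the phenol channel over cyclobutenone or indene formation.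

Step 13
Reactants: 21 2-[(2E,6E,9E,11S)-11-hydroxy-3,7,11,15-tetramethylhexadeca-2,6,9,14-tetraen-1-yl]-4-methoxy-6-methylphenol
Product: 22 2-[(2E,6E,9E,11S)-11-hydroxy-3,7,11,15-tetramethylhexadeca-2,6,9,14-tetraen-1-yl]-6-methylcyclohexa-2,5-diene-1,4-dione
Conditions: (NH4)2Ce(NO3)6 (2.2 equiv), MeCN/H2O, 0 °C, short contact time
Reagents that add atoms: water, O
Why: Oxidative demethylation of a 4-methoxyphenol by tetravalent cerium: two one-electron oxidations give the aryloxy cation, water adds at C4 and methanol is lost, a fast reaction at 0 °C that is routinely applied to polyprenyl arenes without attack on trisubstituted alkenes.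

Step 14
Reactants: 22 2-[(2E,6E,9E,11S)-11-hydroxy-3,7,11,15-tetramethylhexadeca-2,6,9,14-tetraen-1-yl]-6-methylcyclohexa-2,5-diene-1,4-dione
Product: 23 2-[(2E,6E,9E,11S)-11-hydroxy-3,7,11,15-tetramethylhexadeca-2,6,9,14-tetraen-1-yl]-6-methylbenzene-1,4-diol (CNP0297794.1)
Conditions: Na2S2O4, Et2O/H2O, rt, Ar
Reagents that add atoms: none
Why: Dithionite reduction of a 1,4-benzoquinone to the hydroquinone is a mild two-electron reduction in a two-phase system that touches neither the alkenes nor the tertiary allylic alcohol, so C11′ keeps its (S) configuration.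

**Compound list**

1 | geraniol | CC(C)=CCC/C(C)=C/CO | starting material
2 | (2S,3S)-2,3-epoxygeraniol | OC[C@@H]1O[C@@]1(C)CCC=C(C)C | intermediate
3 | (2R,3S)-1-chloro-2,3-epoxy-3,7-dimethyloct-6-ene | ClC[C@@H]1O[C@@]1(C)CCC=C(C)C | intermediate
4 | (S)-dehydrolinalool, (3S)-3,7-dimethyloct-6-en-1-yn-3-ol | CC(C)=CCC[C@](C)(O)C#C | intermediate
5 | geranyl acetate | CC(C)=CCC/C(C)=C/COC(C)=O | starting material
6 | (2E,6E)-8-hydroxy-3,7-dimethylocta-2,6-dien-1-yl acetate | OC/C(C)=C/CC/C(C)=C/COC(C)=O | intermediate
7 | (2E,6E)-8-bromo-3,7-dimethylocta-2,6-dien-1-yl acetate | BrC/C(C)=C/CC/C(C)=C/COC(C)=O | intermediate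
8 | (2E,6E,11S)-11-hydroxy-3,7,11,15-tetramethylhexadeca-2,6,14-trien-9-yn-1-yl acetate | CC(C)=CCC[C@](C)(O)C#CC/C(C)=C/CC/C(C)=C/COC(C)=O | intermediate
9 | (2E,6E,9E,11S)-3,7,11,15-tetramethylhexadeca-2,6,9,14-tetraene-1,11-diol | CC(C)=CCC[C@](C)(O)/C=C/C/C(C)=C/CC/C(C)=C/CO | intermediate
10 | (2E,6E,9E,11S)-11-hydroxy-3,7,11,15-tetramethylhexadeca-2,6,9,14-tetraen-1-yl methanesulfonate (not isolated) | CC(C)=CCC[C@](C)(O)/C=C/C/C(C)=C/CC/C(C)=C/COS(C)(=O)=O | intermediate
11 | (6S,7E,10E,14E)-16-bromo-2,6,10,14-tetramethylhexadeca-2,7,10,14-tetraen-6-ol | CC(C)=CCC[C@](C)(O)/C=C/C/C(C)=C/CC/C(C)=C/CBr | intermediate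
12 | trimethylsilylacetylene | C#C[Si](C)(C)C | starting material
13 | (6S,7E,10E,14E)-2,6,10,14-tetramethyl-18-(trimethylsilyl)octadeca-2,7,10,14-tetraen-17-yn-6-ol | CC(C)=CCC[C@](C)(O)/C=C/C/C(C)=C/CC/C(C)=C/CC#C[Si](C)(C)C | intermediate
14 | (6S,7E,10E,14E)-2,6,10,14-tetramethyloctadeca-2,7,10,14-tetraen-17-yn-6-ol | CC(C)=CCC[C@](C)(O)/C=C/C/C(C)=C/CC/C(C)=C/CC#C | intermediate
15 | (E)-1-bromoprop-1-ene | C/C=C/Br | starting material
16 | chromium hexacarbonyl | O=C=[Cr](=C=O)(=C=O)(=C=O)(=C=O)=C=O | starting material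
17 | (E)-prop-1-enyllithium (not isolated) | C/C=C/[Li] | intermediate
18 | lithium pentacarbonyl[(2E)-1-oxidobut-2-en-1-ylidene]chromate (not isolated) | [Li+].C/C=C/C([O-])=[Cr](=C=O)(=C=O)(=C=O)(=C=O)=C=O | intermediate
19 | pentacarbonyl[(2E)-1-methoxybut-2-en-1-ylidene]chromium | COC(/C=C/C)=[Cr](=C=O)(=C=O)(=C=O)(=C=O)=C=O | intermediate
20 | tricarbonyl(η6-arene)chromium complex of phenol 21, Cr(CO)3 bound to the benzene ring (not isolated) | CC(C)=CCC[C@](C)(O)/C=C/C/C(C)=C/CC/C(C)=C/Cc1cc(OC)cc(C)c1O.O=C=[Cr](=C=O)=C=O | intermediate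
21 | 2-[(2E,6E,9E,11S)-11-hydroxy-3,7,11,15-tetramethylhexadeca-2,6,9,14-tetraen-1-yl]-4-methoxy-6-methylphenol | CC(C)=CCC[C@](C)(O)/C=C/C/C(C)=C/CC/C(C)=C/Cc1cc(OC)cc(C)c1O | intermediate
22 | 2-[(2E,6E,9E,11S)-11-hydroxy-3,7,11,15-tetramethylhexadeca-2,6,9,14-tetraen-1-yl]-6-methylcyclohexa-2,5-diene-1,4-dione | CC(C)=CCC[C@](C)(O)/C=C/C/C(C)=C/CC/C(C)=C/CC1=CC(=O)C=C(C)C1=O | intermediate
23 | 2-[(2E,6E,9E,11S)-11-hydroxy-3,7,11,15-tetramethylhexadeca-2,6,9,14-tetraen-1-yl]-6-methylbenzene-1,4-diol | CC(C)=CCC[C@](C)(O)/C=C/C/C(C)=C/CC/C(C)=C/Cc1cc(O)cc(C)c1O | target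

**Count**

Total steps: 14. Longest linear sequence: 11 steps (steps 1, 2, 3, 6, 7, 8, 9, 10, 12, 13, 14, from geraniol).

**Steps most likely to fail**

Step 12. After alkyne insertion the chromium vinylcarbene may fail to take up CO and drain into cyclobutenone, furan or alkyne-oligomer channels, and the free hydroxyl may intercept the ketene, so that the valuable enyne is consumed unproductively. The fallback sets out from bromide 11 and comes back at quinone 22; it brings the arene in preformed.
- Commercial 4-methoxy-2-methylphenol is brominated at its only free ortho position (N-bromosuccinimide, MeCN, 0 °C) to 2-bromo-4-methoxy-6-methylphenol F1.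
- F1 is O-methylated (MeI, K2CO3, acetone) to 1-bromo-2,5-dimethoxy-3-methylbenzene F2, which Mg in THF converts into (2,5-dimethoxy-3-methylphenyl)magnesium bromide F3.
- F3 (excess, one equivalent being consumed by the hydroxyl of 11) is coupled with 11 under CuI catalysis (THF, −20 °C → rt), SN2 at the primary allylic carbon, to give (6S,7E,10E,14E)-16-(2,5-dimethoxy-3-methylphenyl)-2,6,10,14-tetramethylhexadeca-2,7,10,14-tetraen-6-ol F4.
- (NH4)2Ce(NO3)6 in MeCN/H2O at 0 °C oxidises the hydroquinone dimethyl ether F4 to 22.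

Step 6. The copper acetylide may attack the allylic system of 7 at C6 (SN2′) and give the branched enyne, and oxidative dimerisation of 4 may use up the alkyne. The fallback sets out from alkynol 4 and comes back at diol 9, making neither the copper coupling nor the hydride reduction necessary.
- Pd-catalysed hydrostannation of 4 (Bu3SnH, PdCl2(PPh3)2, THF, 0 °C) places tin on the terminal carbon and gives (1E,3S)-3,7-dimethyl-1-(tributylstannyl)octa-1,6-dien-3-ol F5.
- Stille coupling of F5 with bromide 7 (PdCl2(MeCN)2, DMF, rt) forms the C8′–C9′ bond with the 9′E alkene already in place and gives (2E,6E,9E,11S)-11-hydroxy-3,7,11,15-tetramethylhexadeca-2,6,9,14-tetraen-1-yl acetate F6.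
- Methanolysis of F6 (K2CO3, MeOH, rt) gives 9.

Step 13. Nitric acid set free during the cerium oxidation may ionise the tertiary allylic alcohol (1,3-transposition or dehydration), and tetravalent cerium may fragment it. The fallback sets out from phenol 21 and comes back at quinone 22.
- PhI(OAc)2 in MeOH at 0 °C performs the two-electron oxidation and traps the cation with methanol as the quinone monoketal, 2-[(2E,6E,9E,11S)-11-hydroxy-3,7,11,15-tetramethylhexadeca-2,6,9,14-tetraen-1-yl]-4,4-dimethoxy-6-methylcyclohexa-2,5-dien-1-one F7.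
- F7 is hydrolysed to 22 with dilute aqueous acetic acid in acetone at rt, conditions a tertiary allylic alcohol tolerates.

**Further compounds**

F1 | step 12 | 2-bromo-4-methoxy-6-methylphenol | COc1cc(C)c(O)c(Br)c1
F2 | step 12 | 1-bromo-2,5-dimethoxy-3-methylbenzene | COc1cc(C)c(OC)c(Br)c1
F3 | step 12 | (2,5-dimethoxy-3-methylphenyl)magnesium bromide | COc1cc(C)c(OC)c([Mg]Br)c1
F4 | step 12 | (6S,7E,10E,14E)-16-(2,5-dimethoxy-3-methylphenyl)-2,6,10,14-tetramethylhexadeca-2,7,10,14-tetraen-6-ol | CC(C)=CCC[C@](C)(O)/C=C/C/C(C)=C/CC/C(C)=C/Cc1cc(OC)cc(C)c1OC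
F5 | step 6 | (1E,3S)-3,7-dimethyl-1-(tributylstannyl)octa-1,6-dien-3-ol | CC(C)=CCC[C@](C)(O)/C=C/[Sn](CCCC)(CCCC)CCCC
F6 | step 6 | (2E,6E,9E,11S)-11-hydroxy-3,7,11,15-tetramethylhexadeca-2,6,9,14-tetraen-1-yl acetate | CC(C)=CCC[C@](C)(O)/C=C/C/C(C)=C/CC/C(C)=C/COC(C)=O
F7 | step 13 | 2-[(2E,6E,9E,11S)-11-hydroxy-3,7,11,15-tetramethylhexadeca-2,6,9,14-tetraen-1-yl]-4,4-dimethoxy-6-methylcyclohexa-2,5-dien-1-one | CC(C)=CCC[C@](C)(O)/C=C/C/C(C)=C/CC/C(C)=C/CC1=CC(OC)(OC)C=C(C)C1=O
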